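The meeting took up the flask to be read at 15 h. Its 0.0550 M of coupling partner stands above its 0.050 M of solid substrate, so solid substrate is the limiting reagent.

| flask | solid substrate | coupling partner | remark | time |
|---|---|---|---|---|
| maple | 0.050 M | 0.077 M | run made earlier |  |
| cedar | 0.050 M | 0.12 M | run made earlier |  |
| flask | 0.050 M | 0.0550 M |  | 15 h |

- maple (time / h: target / %, solid substrate / %): 1.33: 48.1, 48.4; 4.00: 94.9, 0; 6.00: 95.1, 0; 10.0: 94.6, 0; 15.0: 95.1, 0.2; 20.0: 94.8, 0
- cedar (time / h: target / %, solid substrate / %): 1.33: 58.5, 40.0; 4.00: 98.8, 0.3; 6.00: 99.2, 0; 10.0: 99.3, 0; 15.0: 98.5, 0; 20.0: 98.6, 0.1

(standard deviation of a reading: 0.3 percentage points)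

1. which holds at 15 h: what has brought the reaction to rest, or that it has not come to rest (for what has run out or reacted, a solid counts together with what of it has only dissolved) (forward and back rates have come level / all of the solid substrate has reacted / it is still moving / the coupling partner has run out first)
2. target at 15 h, in percent of the solid substrate charged

- given per volume of solution although it is solid: solid substrate
- the analysis behind the earlier runs scatters by 0.3 percentage points, standard deviation
- at the start none of the solid substrate is in solution
- what has only dissolved of solid substrate counts as not reacted
- the reaction counts as stopped when no species that holds the solid substrate changes by six tenths of a point or more over the second half of the time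

It was noted that solid substrate reads 0% at 4.00 h in the maple run and 0.3% in the cedar run. Target then stays flat, at 94.9% and 98.9%.

I proposed one measure, a selectivity factor. The maple split, target at rest over the missing part of the charge, reads 18.6. The cedar split reads 88.3. An even split, 1, is the zero of this scale.

I set each split against the coupling partner at mid-course, taken as its charge less half of the solid substrate charge. That is 0.0520 M and 0.0950 M, which gives an order of 2.58. For the flask, mid-course partner is 0.0300 M. I therefore reckoned a split of 4.49, or 81.8% target. I read the missing part as lost for good, so that the flask rests once its solid substrate has reacted.

The forecast's author argued for 85% of target, with this end: forward and back rates have come level. The author read the missing part as dissolved substrate “held in equilibrium with the target”. The forecast's figure of 85% stands above my 81.8%. The meeting recorded both views.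

The flask gives 85.1% of target at 15 h, and its end is this: all of the solid substrate has reacted.

    solid substrate ⇌ starting material, rate k1*(cs1 - [starting material]) while solid is left; crystals form when [starting material] > cs1 (solubility = 3.60 mM, k = 0.00210 s⁻¹)
    2 starting material → homo dimer (k = 0.0600 M⁻¹ s⁻¹)
    starting material + coupling partner → target, rate k3*[starting material]*[coupling partner]^1.5 (k = 0.290 M⁻¹·⁵ s⁻¹)

At 15.0 h the flask holds 85.1% target and 14.9% homo dimer, a split of 5.70, above my 4.49 and below the maple 18.6. At 1.56 h in the flask, starting material goes to target 8.1 times as fast as to homo dimer, which is higher than that whole-run split. The neighbour charged with 0.12 M of solid substrate has 0.458 equiv of coupling partner. At 15.0 h that neighbour holds 44.5% target and 40.1% homo dimer, with 15% of its charge still solid or dissolved. Target over homo dimer in that neighbour reads 1.11.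

(The data come from a simulation with constants of no real substance; noise was put on by code.)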